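## The problem

Target 18 is a linear phlorotannin-type pentamer: five benzene rings, lettered A to E in the order of the SMILES string (A is the 2,4,6-trihydroxyphenoxy end, E the 3,4,5-trihydroxyphenoxy end), joined only by four diaryl ether oxygens and carrying thirteen free hydroxyls. It has no stereocentre and no stereogenic axis, so the whole task is regiochemical: deciding which oxygen on each ring is a bridge. Ring C is the hardest ring: it is pentaoxygenated, and its two bridging oxygens sit on adjacent carbons (C1 to ring B, C6 to ring D) and must be told apart from three further oxygens. Ring D is a 2,6-dioxygenated hydroquinone whose hindered oxygen bonds to ring E and whose open oxygen bonds to ring C. Rings this electron-rich give no handle for nucleophilic aromatic substitution, so the activation for ether formation has to be borrowed and later erased. The free polyphenol, with its pyrogallol and hydroxyquinol units, oxidises readily in air and base, so all hydroxyls must stay masked until the last step and the unmasking must leave the diaryl ethers intact. The enabling feature is that rings A, B and E each carry a hydroxyl at C4 para to the ether-linked C1 (on ring B also ortho to the C3 and C5 oxygens). A formyl group at those three C4 atoms activates exactly the needed positions for fluoride displacement and is then converted to the hydroxyl by aryl migration to oxygen.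

## Retrosynthesis

**18 to 17.** The ten O–CH3 bonds are cut last. Methyl ethers are the only masks that survive peracid, carbonate, methoxide, copper and aqueous acid throughout, and Lewis-acid demethylation cleaves sp3 C–O bonds without touching the sp2 C–O bonds of the diaryl ethers. The forward reaction must be exhaustive on triphenol 17.

**17 to 16 to 15 (key disconnection).** The C4–O bonds of rings A, B and E are cut together, through tris-formate 16, back to the aryl–CHO bonds of tris-aldehyde 15. This is preferred over carrying these oxygens through the assembly as ethers, because as formyl groups they make each of rings A, B and E an SNAr partner and then disappear into the substitution pattern of the target. The precursor 15 carries ten of the thirteen non-bridging oxygens and all four ether bonds. The forward step requires aryl rather than hydride migration at all three sites, with rings C and D left unoxidised.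

**15 to 13 + 14.** The ring D O–ring E C1 bond is cut. Fluoride 14 carries its formyl group para to fluorine, and the ring D phenol 13 attacks its unflanked carbon. This bond is made last among the ethers because ring E's formyl group must not be present while an earlier formyl group is oxidised. The forward reaction is an SNAr with a 2,6-dimethoxy-flanked phenoxide.

**13 to 12 to 11 to 8 + 10.** The ring D oxygen is re-masked as its methoxymethyl ether (12), the ring B methoxy group is traced back to fluorine (11), and the ring B C5–O bond is cut to phenol 8 and difluoride 10. The larger, weaker nucleophile 8 is given the more reactive difluoride, and the small methoxide is kept for the deactivated last fluorine. The acetal is chosen because it tolerates every intervening step and leaves under conditions harmless to two aryl aldehydes.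

**10 to 1 + 9.** The ring A O–ring B C1 bond is cut. Syringaldehyde 1 already has the ring A pattern: a phenol flanked by two methoxy groups with the latent C4 oxygen para. Trifluoride 9 offers its para fluorine as the least hindered site. The forward step must be para-selective and stop at mono-substitution.

**8 to 6 to 4 + 5.** The ring C C1–O bond is traced to a formyl group (6), so the C–D fragment uses the same formyl-to-hydroxyl tactic one stage earlier, before any other formyl group is present. The ring C C6–O bond is then cut to phenol 4 and bromide 5. Ring C carries three methoxy donors, so SNAr at this carbon is disfavoured and a copper-catalysed coupling assisted by the ortho formyl group is required. Bromide 5 brings all five ring C substituents in the right order.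

**4 to 2 to 1.** The unhindered ring D oxygen is again a former formyl group. Protecting the hindered phenol of 1 (giving 2) and oxidising the aldehyde differentiates the two hydroquinone oxygens of ring D without any selectivity problem. Compound 1 therefore serves as the source of both ring A and ring D.

## Roads not taken

**Alternative 1:** Ring C is built rather than bought, by cutting the bond between its C–H carbon and the neighbouring hydroxyl-bearing carbon. Thermolysis of the squarate-derived cyclobutenone A2 would open it to a dienylketene, whose ketene carbon closes onto the vinyl terminus to give, after tautomerisation, the hydroquinone mono-silyl ether A1. Its merit is real: all five ring C oxygens are placed without any aromatic substitution, and the ring B and ring D oxygens emerge already differentiated. That solves the ring C problem more cleanly than the copper coupling of step 3, which is the least comfortable bond formation in the chosen plan. The weak points are that A2 needs a lithiated aryl vinyl ether of the A–B unit, cryogenic addition and silylation of a tertiary alkoxide. After the key step, A1 still needs methylation, desilylation and the attachment of rings D and E at a hindered oxygen, with no activation unless formyl chemistry is brought back in. The key step makes one C–C bond of a ring that is available with the right oxygens as 5, whereas the chosen plan's key step makes three C–O bonds of the target. The chosen route is also shorter and uses no organolithium chemistry.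

**Alternative 2:** Ring A is built by cutting two of its C–C bonds. A methoxide-mediated double Claisen condensation of aryloxymalonate A4 with dimethyl 3-oxopentanedioate A5 would give the pentamer A3, with ring A as a dimethyl trihydroxyisophthalate. Its merit is that the most hindered ether oxygen of ring A (flanked by two hydroxyls) is installed by simple O-alkylation, and ring A arrives with free hydroxyls. Its weaknesses are decisive here. The condensation is run on a fully assembled B–E tetramer, so a reaction of classically modest efficiency comes at the very end of a linear sequence. Two ester carbons are built in only to be excised by hydrolysis and decarboxylation. Rings B to E, including the 3,4,5-trimethoxyphenyl ether at the hindered ring D oxygen, must still be joined without any activating group. The ring A ether is in fact the easiest bond of the chosen plan (step 5), so this alternative solves what needs no solving and leaves the hard ether bonds unaided.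

**Alternative 3:** This is the closest relative: both ring B ether bonds are cut at once. In one pot, 2,4,6-trimethoxyphenol A7 would displace the para fluorine of 9, phenol A8 (the C–D–E fragment) one ortho fluorine and methoxide the last, giving mono-aldehyde A6. It is more convergent than the chosen plan, forms three bonds in one operation, and ends with a single oxidation at the most electron-rich formyl ring, which is easier than a triple oxidation. On those counts it is better. Its costs lie elsewhere. A8 contains a 3,4,5-trimethoxyphenyl ring E bonded to the doubly flanked ring D oxygen with no activating group, so the hardest ether of the molecule is left to a hindered unactivated coupling. A7 is an oxidation-prone nucleophile. The one-pot sequence depends on three nucleophiles each finding the right fluorine in turn. The chosen plan is the stepwise form of the same linchpin, in which rings A and E also carry formyl groups. It pays for this with a triple instead of a single aryl migration and one more isolated SNAr step, and gains formyl activation for the D–E bond and a controlled order of substitution on ring B.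

Key step: step 10

Assumption: the target is achiral, so no step has to set configuration, and the aryl halides 5, 9 and 14 are taken as purchasable building blocks.

## Route

Step 1
Reactants: 1 syringaldehyde (4-hydroxy-3,5-dimethoxybenzaldehyde)
Product: 2 3,5-dimethoxy-4-(methoxymethoxy)benzaldehyde
Conditions: MOMCl, i-Pr2NEt, CH2Cl2, 0 °C to rt
Reagents that add atoms: chloromethyl methyl ether, COCCl
Why: O-alkylation of the acidic, hindered phenol (methoxymethyl protection); the acetal should survive peracid, carbonate, copper catalysis, fluoride and methoxide in steps 2 to 7 and leave later under mild aqueous acid.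

Step 2
Reactants: 2 3,5-dimethoxy-4-(methoxymethoxy)benzaldehyde
Product: 4 3,5-dimethoxy-4-(methoxymethoxy)phenol, via ring D formate 3 (not isolated)
Conditions: mCPBA, CH2Cl2, 0 °C to rt; aq. NaHCO3 wash; then K2CO3 (cat.), MeOH, rt
Reagents that add atoms: 3-chloroperbenzoic acid (mCPBA), OOC(=O)c1cccc(Cl)c1
Why: Baeyer–Villiger (Dakin-type) oxidation of a 3,4,5-trialkoxybenzaldehyde, in which the para oxygen favours aryl migration, followed by transesterification of the labile formate. This frees the unhindered ring D oxygen while the hindered one stays masked.

Step 3
Reactants: 4 3,5-dimethoxy-4-(methoxymethoxy)phenol; 5 2-bromo-3,4,5-trimethoxybenzaldehyde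
Product: 6 2-[3,5-dimethoxy-4-(methoxymethoxy)phenoxy]-3,4,5-trimethoxybenzaldehyde
Conditions: CuI (10 mol %), picolinic acid (20 mol %), K3PO4, DMSO, 90 °C, argon
Reagents that add atoms: none
Why: Ullmann diaryl ether synthesis with monovalent copper and picolinic acid, a system suited to ortho-substituted partners. The ortho formyl group eases C–Br activation, and the unhindered, electron-rich phenoxide of 4 is the favourable nucleophile type.

Step 4
Reactants: 6 2-[3,5-dimethoxy-4-(methoxymethoxy)phenoxy]-3,4,5-trimethoxybenzaldehyde
Product: 8 2-[3,5-dimethoxy-4-(methoxymethoxy)phenoxy]-3,4,5-trimethoxyphenol, via ring C formate 7 (not isolated)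
Conditions: mCPBA, CH2Cl2, 0 °C to rt; aq. NaHCO3 wash; then K2CO3 (cat.), MeOH, rt
Reagents that add atoms: 3-chloroperbenzoic acid (mCPBA), OOC(=O)c1cccc(Cl)c1
Why: Baeyer–Villiger oxidation in which the ortho aryloxy and para methoxy donors of ring C favour aryl over hydride migration; methanolysis then frees the ring C hydroxyl next to the C–H position, the oxygen that must bond to ring B.

Step 5
Reactants: 1 syringaldehyde; 9 2,4,6-trifluorobenzaldehyde
Product: 10 2,6-difluoro-4-(4-formyl-2,6-dimethoxyphenoxy)benzaldehyde
Conditions: K2CO3, DMF, 0 °C to rt (slight excess of 9)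
Reagents that add atoms: none
Why: Formyl-activated SNAr; the doubly flanked phenoxide of 1 should attack the para fluorine, the only one not next to the formyl group, and the excess of 9 with the deactivating effect of the first aryloxy group limits double substitution.

Step 6
Reactants: 8 2-[3,5-dimethoxy-4-(methoxymethoxy)phenoxy]-3,4,5-trimethoxyphenol; 10 2,6-difluoro-4-(4-formyl-2,6-dimethoxyphenoxy)benzaldehyde
Product: 11 2-{2-[3,5-dimethoxy-4-(methoxymethoxy)phenoxy]-3,4,5-trimethoxyphenoxy}-6-fluoro-4-(4-formyl-2,6-dimethoxyphenoxy)benzaldehyde
Conditions: K2CO3, DMF, 50 °C (1:1 stoichiometry)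
Reagents that add atoms: none
Why: Formyl-activated SNAr at one of two equivalent ortho fluorines; the new aryloxy donor slows a second displacement, and C–F is far more reactive than C–OAr in addition–elimination, so the existing ether should persist.

Step 7
Reactants: 11 the ring B fluoride of step 6
Product: 12 2-{2-[3,5-dimethoxy-4-(methoxymethoxy)phenoxy]-3,4,5-trimethoxyphenoxy}-4-(4-formyl-2,6-dimethoxyphenoxy)-6-methoxybenzaldehyde
Conditions: NaOMe, MeOH–THF, 50 °C
Reagents that add atoms: sodium methoxide, [Na+].[O-]C
Why: SNAr of the last ortho fluorine by a small, strong nucleophile suited to the now deactivated ring; fluoride leaves much faster than aryloxide, and the non-enolisable aldehydes only form hemiacetals reversibly.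

Step 8
Reactants: 12 the methoxymethyl-protected A–B–C–D dialdehyde
Product: 13 4-(4-formyl-2,6-dimethoxyphenoxy)-2-[2-(4-hydroxy-3,5-dimethoxyphenoxy)-3,4,5-trimethoxyphenoxy]-6-methoxybenzaldehyde
Conditions: 3 M aq. HCl, THF, 40 °C
Reagents that add atoms: none
Why: Acid hydrolysis of the methoxymethyl acetal; diaryl ethers, aryl methyl ethers and aryl aldehydes are inert to dilute aqueous acid, and water intercepts the oxocarbenium ion before it can alkylate the electron-rich rings.

Step 9
Reactants: 13 the ring D phenol of step 8; 14 4-fluoro-2,6-dimethoxybenzaldehyde
Product: 15 pentamer tris-aldehyde, 4-(4-formyl-2,6-dimethoxyphenoxy)-2-{2-[4-(4-formyl-3,5-dimethoxyphenoxy)-3,5-dimethoxyphenoxy]-3,4,5-trimethoxyphenoxy}-6-methoxybenzaldehyde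
Conditions: Cs2CO3, DMSO, 90 °C, argon (excess 14)
Reagents that add atoms: none
Why: Formyl-activated SNAr of the 2,6-dimethoxy-flanked phenoxide on the unflanked para fluorine of 14, the reactivity known for 2,6-dimethoxyphenol with 4-fluorobenzaldehydes; the methoxy groups of 14 are meta to the site of attack and do not destabilise the Meisenheimer intermediate.

Step 10
Reactants: 15 pentamer tris-aldehyde
Product: 16 pentamer tris-formate (each formyl group of 15 replaced by a formyloxy group, at C4 of rings A, B and E)
Conditions: mCPBA (4.5 equiv), CH2Cl2, 0 °C to rt
Reagents that add atoms: 3-chloroperbenzoic acid (mCPBA), OOC(=O)c1cccc(Cl)c1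
Why: The peracid adds to each formyl carbon to give a Criegee adduct, and the aryl group antiperiplanar to the O–O bond migrates from carbon to oxygen as 3-chlorobenzoate leaves, giving the aryl formate. The closest known reactions are the mCPBA oxidations of 3,4,5-trimethoxy- and 2,4,6-trimethoxybenzaldehyde to the corresponding aryl formates. No ring is closed and no stereocentre is formed; the step makes the three C4–O bonds of rings A, B and E. The selectivity needed is aryl over hydride migration at every site and formyl over arene oxidation. Ring E has two ortho methoxy groups and a para aryloxy oxygen, ring B has an ortho methoxy, an ortho aryloxy and a para aryloxy oxygen, and ring A has a para aryloxy oxygen; each stabilises the electron-poor migrating carbon. Ring A is the least assisted, but once ring B has become a formate the bridging oxygen is a better donor toward ring A, so the likely order of events helps. Rings C and D bear no carbonyl group, and low temperature with a measured excess of peracid should leave them untouched.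

Step 11
Reactants: 16 pentamer tris-formate
Product: 17 pentamer triphenol (hydroxyl at C4 of rings A, B and E; ten methyl ethers)
Conditions: K2CO3 (cat.), MeOH–THF, rt, argon; dilute HCl work-up
Reagents that add atoms: none
Why: Base-catalysed transesterification of aryl formates, fast at room temperature; the molecule contains no other ester, and exclusion of air protects the electron-rich phenols.

Step 12
Reactants: 17 pentamer triphenol
Product: 18 target tridecaphenol (CNP0228612.0)
Conditions: BBr3 (excess), CH2Cl2, −78 °C to rt; ice-water quench, argon
Reagents that add atoms: none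
Why: Lewis-acid ether cleavage: BBr3 binds each methoxy oxygen and bromide attacks the methyl carbon (SN2), which spares the sp2 C–O bonds of the four diaryl ethers. This is the usual method for exhaustive demethylation of polymethoxylated diaryl ethers.

## Compound list

1 | syringaldehyde (4-hydroxy-3,5-dimethoxybenzaldehyde) | COc1cc(C=O)cc(OC)c1O | starting material
2 | 3,5-dimethoxy-4-(methoxymethoxy)benzaldehyde | COCOc1c(OC)cc(C=O)cc1OC | intermediate
3 | 3,5-dimethoxy-4-(methoxymethoxy)phenyl formate (ring D formate) | COCOc1c(OC)cc(OC=O)cc1OC | intermediate
4 | 3,5-dimethoxy-4-(methoxymethoxy)phenol | COCOc1c(OC)cc(O)cc1OC | intermediate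
5 | 2-bromo-3,4,5-trimethoxybenzaldehyde | COc1cc(C=O)c(Br)c(OC)c1OC | starting material
6 | 2-[3,5-dimethoxy-4-(methoxymethoxy)phenoxy]-3,4,5-trimethoxybenzaldehyde | COCOc1c(OC)cc(Oc2c(C=O)cc(OC)c(OC)c2OC)cc1OC | intermediate
7 | 2-[3,5-dimethoxy-4-(methoxymethoxy)phenoxy]-3,4,5-trimethoxyphenyl formate (ring C formate) | COCOc1c(OC)cc(Oc2c(OC=O)cc(OC)c(OC)c2OC)cc1OC | intermediate
8 | 2-[3,5-dimethoxy-4-(methoxymethoxy)phenoxy]-3,4,5-trimethoxyphenol | COCOc1c(OC)cc(Oc2c(O)cc(OC)c(OC)c2OC)cc1OC | intermediate
9 | 2,4,6-trifluorobenzaldehyde | O=Cc1c(F)cc(F)cc1F | starting material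
10 | 2,6-difluoro-4-(4-formyl-2,6-dimethoxyphenoxy)benzaldehyde | COc1cc(C=O)cc(OC)c1Oc1cc(F)c(C=O)c(F)c1 | intermediate
11 | A–B–C–D fluoride: 2-{2-[3,5-dimethoxy-4-(methoxymethoxy)phenoxy]-3,4,5-trimethoxyphenoxy}-6-fluoro-4-(4-formyl-2,6-dimethoxyphenoxy)benzaldehyde | COc1cc(C=O)cc(OC)c1Oc1cc(F)c(C=O)c(Oc2cc(OC)c(OC)c(OC)c2Oc2cc(OC)c(OCOC)c(OC)c2)c1 | intermediate
12 | A–B–C–D dialdehyde, ring D as methoxymethyl ether: 2-{2-[3,5-dimethoxy-4-(methoxymethoxy)phenoxy]-3,4,5-trimethoxyphenoxy}-4-(4-formyl-2,6-dimethoxyphenoxy)-6-methoxybenzaldehyde | COc1cc(C=O)cc(OC)c1Oc1cc(OC)c(C=O)c(Oc2cc(OC)c(OC)c(OC)c2Oc2cc(OC)c(OCOC)c(OC)c2)c1 | intermediate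
13 | A–B–C–D dialdehyde with free ring D phenol: 4-(4-formyl-2,6-dimethoxyphenoxy)-2-[2-(4-hydroxy-3,5-dimethoxyphenoxy)-3,4,5-trimethoxyphenoxy]-6-methoxybenzaldehyde | COc1cc(C=O)cc(OC)c1Oc1cc(OC)c(C=O)c(Oc2cc(OC)c(OC)c(OC)c2Oc2cc(OC)c(O)c(OC)c2)c1 | intermediate
14 | 4-fluoro-2,6-dimethoxybenzaldehyde | COc1cc(F)cc(OC)c1C=O | starting material
15 | pentamer tris-aldehyde (formyl at C4 of rings A, B and E, all other oxygens methylated) | COc1cc(C=O)cc(OC)c1Oc1cc(OC)c(C=O)c(Oc2cc(OC)c(OC)c(OC)c2Oc2cc(OC)c(Oc3cc(OC)c(C=O)c(OC)c3)c(OC)c2)c1 | intermediate
16 | pentamer tris-formate (formyloxy at C4 of rings A, B and E) | COc1cc(OC=O)cc(OC)c1Oc1cc(OC)c(OC=O)c(Oc2cc(OC)c(OC)c(OC)c2Oc2cc(OC)c(Oc3cc(OC)c(OC=O)c(OC)c3)c(OC)c2)c1 | intermediate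
17 | pentamer triphenol (hydroxyl at C4 of rings A, B and E, ten methyl ethers) | COc1cc(O)cc(OC)c1Oc1cc(OC)c(O)c(Oc2cc(OC)c(OC)c(OC)c2Oc2cc(OC)c(Oc3cc(OC)c(O)c(OC)c3)c(OC)c2)c1 | intermediate
18 | CNP0228612.0, the free tridecahydroxy pentamer | Oc1cc(O)c(Oc2cc(O)c(O)c(Oc3cc(O)c(O)c(O)c3Oc3cc(O)c(Oc4cc(O)c(O)c(O)c4)c(O)c3)c2)c(O)c1 | target

## Step count and risks

Total step count: 12. Longest linear sequence: 11 steps (steps 1 to 4 and 6 to 12); step 5 is a one-step side branch.

**Step 10 (key step).** The most likely failure is hydride migration in the Criegee adduct of ring A, whose only resonance donor is an aryloxy oxygen shared with a formyl-bearing ring; this would over-oxidise that site to a carboxylic acid. A second failure is slow attack of excess peracid on the electron-rich rings C and D once the reaction is pushed to complete all three sites. The fallback sets out from 15 and comes back to the route at 17. Addition of MeMgBr (THF, 0 °C) to the three formyl groups gives the tris(1-hydroxyethyl) pentamer F1, a diastereomer mixture of no consequence. MnO2 in CH2Cl2 oxidises it to the tris(methyl ketone) F2. Baeyer–Villiger oxidation with mCPBA and catalytic CF3CO2H then gives the tris-acetate F3; in these ketones hydride migration is impossible and the electron-rich aryl group out-migrates methyl. K2CO3 in MeOH releases 17.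

**Step 3.** The bromide of 5 is flanked on both sides, so C–Br activation and C–O bond formation at copper may be slow. Protodebromination of 5 and oxidative degradation of the electron-rich phenoxide of 4 would then take over. The fallback sets out from 5 and 4 and comes back at 6. Pinnick oxidation of 5 (NaClO2, NaH2PO4, 2-methyl-2-butene, t-BuOH/H2O) gives 2-bromo-3,4,5-trimethoxybenzoic acid F4. Its potassium salt is condensed with 4 (Cu powder, K2CO3, DMF, 110 °C); the ortho carboxylate chelates copper and is known to accelerate substitution at hindered ortho-bromobenzoates. This gives the diaryl ether acid F5. BH3·THF reduces it to the benzyl alcohol F6, and MnO2 in CH2Cl2 returns aldehyde 6.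

**Step 9.** The phenoxide of 13 is hindered and 14 is only moderately activated, so forcing conditions may be needed. Under them the phenoxide or liberated fluoride could attack the formyl-activated aryloxy carbons of ring B, leading to ether exchange and fragmentation of the tetramer. Air oxidation of the hydroquinone-type phenoxide is a further risk. The fallback sets out from 13 and comes back at 15. It is a Chan–Lam–Evans coupling of 13 with (4-formyl-3,5-dimethoxyphenyl)boronic acid F7 (Cu(OAc)2, pyridine, 4 Å molecular sieves, CH2Cl2, air, rt). This oxidative coupling promoted by divalent copper acetate runs at room temperature without a strong base or free fluoride, so the existing ethers are not exposed to exchange, and it is known to accept ortho-disubstituted phenols.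

**Step 12.** Cleavage of ten methyl ethers may stop short, leaving partially methylated congeners that cannot be separated from the free polyphenol. The pyrogallol and hydroxyquinol rings of 18 may also oxidise during aqueous isolation and chromatography. The fallback sets out from 17 and comes back at 18. The crude demethylation mixture is acetylated directly (Ac2O, pyridine) to the tridecaacetate F8, a neutral, air-stable compound that can be purified on silica and separated from under-demethylated material. Acid methanolysis under argon (HCl generated from AcCl in MeOH) then releases 18 with only volatile by-products.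

## Further compounds

F1 | step 10 | tris(1-hydroxyethyl) pentamer, 15 with each CHO replaced by CH(OH)CH3 (mixture of diastereomers, configuration not controlled) | COc1cc(C(C)O)cc(OC)c1Oc1cc(OC)c(C(C)O)c(Oc2cc(OC)c(OC)c(OC)c2Oc2cc(OC)c(Oc3cc(OC)c(C(C)O)c(OC)c3)c(OC)c2)c1
F2 | step 10 | tris(methyl ketone) pentamer, acetyl at C4 of rings A, B and E | COc1cc(C(C)=O)cc(OC)c1Oc1cc(OC)c(C(C)=O)c(Oc2cc(OC)c(OC)c(OC)c2Oc2cc(OC)c(Oc3cc(OC)c(C(C)=O)c(OC)c3)c(OC)c2)c1
F3 | step 10 | pentamer tris-acetate, acetoxy at C4 of rings A, B and E | COc1cc(OC(C)=O)cc(OC)c1Oc1cc(OC)c(OC(C)=O)c(Oc2cc(OC)c(OC)c(OC)c2Oc2cc(OC)c(Oc3cc(OC)c(OC(C)=O)c(OC)c3)c(OC)c2)c1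
F4 | step 3 | 2-bromo-3,4,5-trimethoxybenzoic acid | COc1cc(C(=O)O)c(Br)c(OC)c1OC
F5 | step 3 | 2-[3,5-dimethoxy-4-(methoxymethoxy)phenoxy]-3,4,5-trimethoxybenzoic acid | COCOc1c(OC)cc(Oc2c(C(=O)O)cc(OC)c(OC)c2OC)cc1OC
F6 | step 3 | {2-[3,5-dimethoxy-4-(methoxymethoxy)phenoxy]-3,4,5-trimethoxyphenyl}methanol | COCOc1c(OC)cc(Oc2c(CO)cc(OC)c(OC)c2OC)cc1OC
F7 | step 9 | (4-formyl-3,5-dimethoxyphenyl)boronic acid | COc1cc(B(O)O)cc(OC)c1C=O
F8 | step 12 | tridecaacetate of 18 | CC(=O)Oc1cc(OC(C)=O)c(Oc2cc(OC(C)=O)c(OC(C)=O)c(Oc3cc(OC(C)=O)c(OC(C)=O)c(OC(C)=O)c3Oc3cc(OC(C)=O)c(Oc4cc(OC(C)=O)c(OC(C)=O)c(OC(C)=O)c4)c(OC(C)=O)c3)c2)c(OC(C)=O)c1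
A1 | alternative 1 | A–B–C fragment with ring C as hydroquinone mono-silyl ether: 4-(tert-butyldimethylsilyloxy)-5-[2,3-dimethoxy-5-(2,4,6-trimethoxyphenoxy)phenoxy]-2,3-dimethoxyphenol | COc1c(O)cc(Oc2cc(Oc3c(OC)cc(OC)cc3OC)cc(OC)c2OC)c(O[Si](C)(C)C(C)(C)C)c1OC
A2 | alternative 1 | 4-(tert-butyldimethylsilyloxy)-4-{1-[2,3-dimethoxy-5-(2,4,6-trimethoxyphenoxy)phenoxy]vinyl}-2,3-dimethoxycyclobut-2-en-1-one (racemic) | COC1=C(OC)C(O[Si](C)(C)C(C)(C)C)(C(=C)Oc2cc(Oc3c(OC)cc(OC)cc3OC)cc(OC)c2OC)C1=O
A3 | alternative 2 | pentamer with ring A as dimethyl 2,4,6-trihydroxy-5-aryloxyisophthalate, rings B to E permethylated | COC(=O)c1c(O)c(C(=O)OC)c(O)c(Oc2cc(OC)c(OC)c(Oc3cc(OC)c(OC)c(OC)c3Oc3cc(OC)c(Oc4cc(OC)c(OC)c(OC)c4)c(OC)c3)c2)c1O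
A4 | alternative 2 | dimethyl 2-aryloxymalonate, aryl = permethylated rings B–C–D–E | COC(=O)C(Oc1cc(OC)c(OC)c(Oc2cc(OC)c(OC)c(OC)c2Oc2cc(OC)c(Oc3cc(OC)c(OC)c(OC)c3)c(OC)c2)c1)C(=O)OC
A5 | alternative 2 | dimethyl 3-oxopentanedioate | COC(=O)CC(=O)CC(=O)OC
A6 | alternative 3 | permethylated pentamer with formyl at C4 of ring B | COc1cc(OC)c(Oc2cc(OC)c(C=O)c(Oc3cc(OC)c(OC)c(OC)c3Oc3cc(OC)c(Oc4cc(OC)c(OC)c(OC)c4)c(OC)c3)c2)c(OC)c1
A7 | alternative 3 | 2,4,6-trimethoxyphenol | COc1cc(OC)c(O)c(OC)c1
A8 | alternative 3 | C–D–E phenol: 2-[3,5-dimethoxy-4-(3,4,5-trimethoxyphenoxy)phenoxy]-3,4,5-trimethoxyphenol | COc1cc(Oc2c(OC)cc(Oc3c(O)cc(OC)c(OC)c3OC)cc2OC)cc(OC)c1OC
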